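**Remarks.** Locants are briarane locants, read from the target SMILES left to right: C16H2=C5, C4 (OH), C3=C2, C1 (methyl C15), C14=C13, C12 (ketone), C11 (methyl C20, OAc), C10, C9 (OAc), C8 (OH), C17 (methyl C18), C19 (lactone C=O), C7 (lactone O), C6 (Cl). The target is (1S,4S,6S,7R,8R,9S,10S,11S,17R), 2E. Ring A is the cyclohexenone C1/C10–C14. Ring B is the six-membered ring C1–C2–C7–C8–C9–C10 of the bicyclic intermediates. In these, β is the face of the angular methyl C15 and α the opposite face. Assumption: racemic 1 is a commercial building block; its stereocentre is erased through the enamine in step 1.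

## Analysis of the target

The target is a chlorinated briarane: a ten-membered carbocycle (C1–C10) trans-fused at C1/C10 to cyclohexenone ring A, with a γ-lactone fused at C7–C8. It has nine stereocentres. Seven are contiguous (C6, C7, C8, C9, C10, C11, C1); C1 is an all-carbon quaternary centre and C8 and C11 are fully substituted carbinol carbons. C4 and C17 stand apart. On the bicyclic framework, H-10 is trans to C15, C20 and the C9 oxygen are cis to C15, and the C8 hydroxyl is on the opposite face. The sensitive groups are the secondary allylic chloride next to the exocyclic methylene (SN2′, elimination), the bis-allylic C4 carbinol, the β-hydroxy lactone (retro-aldol, dehydration) and the tertiary α-acetoxy enone. Two of four oxygens are acetylated, so strong base is excluded late. The difficulty is the ten-membered ring (entropy, transannular strain) and the two stereocentres C4 and C6 that sit in its flexible part, remote from ring A.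

The structure invites one move. The segment C2=C3 (E) – C4(OH) – C5(=C16H2) – C6(Cl) – C7(O) is what an anionic oxy-Cope ring expansion of ring B delivers when C7 carries an allenyl group and C2 an (E)-2-alkoxyvinyl group. C4–C5 forms and C2–C7 breaks. C5 keeps the outer allene carbon as C16. C7 emerges as a dienolate that is chlorinated at C6.

## Retrosynthetic reasoning

35 ← 34 ← 33 ← 32. The free C4 hydroxyl is unveiled last from its 4-methoxybenzyl ether, so that acetylation of O9 and O11 in 33 cannot touch it. The silyl ethers of 32 keep O9 and O11 apart from O7 until the lactone is closed.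

32 ← 30. The C7–O bond is cut: lactone 32 comes from ketone 30 by reduction and acyl transfer from the amide of 31. With O9 silylated, only O7 can take the acyl group. C7 is relayed from the free C8 hydroxyl.

30 ← 27 (key). C4–C5 is cut and C2–C7 is reconnected, which contracts the ten-membered ring to ring B of the trans-decalin 27. This trades a medium ring with two remote stereocentres for a rigid bicycle. The forward step must form the ring, the E alkene, C4, the exocyclic methylene and the C6–Cl bond in one flask.

27 ← 25 ← 21. The allene is a one-carbon homologation of the terminal alkyne 25. The (E)-enol ether of 24 is traced through boronate 23 and aldehyde 22 to the vinyl group of 21, because E geometry is only secure from an E-alkenyl metal species.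

21 ← 20 ← 19 ← 17. C17–C18 is cut (convex-face methylation of lactone 19). C7–C6 is cut (acetylide addition to ketone 17). The lactone is allowed to migrate from O9 to O7 so that O9 can be silylated and C17 alkylated on the correct face; it is then opened to amide 21, which a tertiary alkoxide does not re-acylate.

17 ← 16 ← 15 ← 14 ← 13. The trans-diaxial C8–OH/C9–O pair is an α-epoxide opened at C9 by the C19 carboxyl. C8–C17 is a cross-coupling on iodoenone 14.

13 ← 12. C2–C3 is cut at the only enolisable position of bis-enone 12.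

12 ← 11 ← 9 ← 7. Both enones come from dehydrogenation. The C11 carbinol and the trans ring fusion come from reductive enolate formation on enone 7 and oxidation of enol ether 9.

7 ← 6 ← 1 + 3. Ring A is a Robinson annulation; the quaternary C1 is set with auxiliary 2.

## Alternatives that were turned down

Alternative 1: the textbook disconnection closes the ten-membered ring last at C2=C3 by ring-closing metathesis of seco-diene A1, with ring A and the lactone in place. It was turned down for three reasons. An E-selective closure of a ten-membered ring next to quaternary C1 works against ring strain and transannular repulsion. The catalyst would also meet the exocyclic methylene and the allylic chloride. C4, C6, C7, C8 and C9 would all have to be set in an open chain, which costs more steps than the ring closure saves.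

Alternative 2: a Wharton–Grob fragmentation of tricyclic hydroxy mesylate A2 (third ring C2–C3–C4–C5–C6–C7; C7 alkoxide, equatorial C3 mesylate) would cleave C2–C7 and give the E alkene and the C7 ketone stereospecifically. It was turned down because the C4–C5 bond must still be made, now in an extra annulation. The third ring needs three further stereocentres before it is destroyed, and C6 chlorination remains a separate problem.

Alternative 3: an oxy-Cope of reversed polarity, set up on the 2-hydroxy-2-vinyl-7-allenyl decalin A3 with the carbinol at C2 and the allenyl group at C7, would give a C2 ketone and a C6=C7 alkene. Chlorolactonisation across C6=C7 and a carbonyl transposition at C2 would follow. It was turned down because the C6=C7 alkene is part of a conjugated diene (C16=C5–C6=C7), so the halolactonisation is regiochemically ambiguous (1,2 against 1,4). The C2 ketone needs a three-step transposition, and C4 would be set late on the macrocycle without a relay.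

Key step: step 19

## Route

Step 1
Reactants: 1 7-methyl-1,4-dioxaspiro[4.5]decan-8-one (racemic); 2 (R)-1-phenylethylamine; 3 pent-1-en-3-one
Product: 6 (R)-7-methyl-7-(3-oxopentyl)-1,4-dioxaspiro[4.5]decan-8-one, via imine 4 (not isolated), via alkylated imine 5 (not isolated)
Conditions: 2, cat. TsOH, toluene, Dean–Stark; then 3, THF, 40 °C; then aq. AcOH, rt
Reagents that add atoms: water, O
Why: The secondary enamine tautomer of chiral imine 4 adds to the enone through a compact aza-ene-like transition state on the face away from the phenyl group (Michael addition of a chiral imine), which sets quaternary C1 at its more substituted α-carbon. Hydrolysis returns the auxiliary.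

Step 2
Reactants: 6 (R)-7-methyl-7-(3-oxopentyl)-1,4-dioxaspiro[4.5]decan-8-one
Product: 7 bicyclic enone ketal (C10=C11–C12=O, C7 dioxolane, 1R)
Conditions: NaOMe, MeOH, 60 °C
Reagents that add atoms: none
Why: Intramolecular aldol condensation (second stage of the Robinson annulation) closes ring A as the tetrasubstituted enone. No stereocentre is touched.

Step 3
Reactants: 7 bicyclic enone ketal
Product: 9 tert-butyldimethylsilyl enol ether (C11=C12, H-10 α), via lithium enolate 8 (not isolated)
Conditions: Li, NH3/THF, tBuOH (1 equiv), −78 °C; isoprene; then TBSCl, Et3N, HMPA, THF, 0 °C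
Reagents that add atoms: tert-butyldimethylsilyl chloride, CC(C)(C)[Si](C)(C)Cl
Why: Birch-type reduction of the enone protonates C10 axially, anti to C15, which gives the trans ring fusion. It leaves the C11=C12 enolate regiospecifically, and this is silylated on oxygen.

Step 4
Reactants: 9 tert-butyldimethylsilyl enol ether
Product: 11 7,12-diketone with 11α-OTBS and 11β-methyl, via silyloxy ketone 10 (not isolated)
Conditions: DMDO, acetone/CH2Cl2, −40 °C to rt; then 1 M HCl, THF, rt
Reagents that add atoms: dimethyldioxirane, CC1(C)OO1; water, O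
Why: Rubottom oxidation: the dioxirane attacks the enol ether from the α face, away from the axial C15 methyl, and silyl migration gives the 11α-silyloxy ketone with C20 cis to C15. Aqueous acid then removes the dioxolane while the hindered tertiary silyl ether stays.

Step 5
Reactants: 11 7,12-diketone
Product: 12 bis-enone (C13=C14–C12=O and C8=C9–C7=O)
Conditions: 2-iodoxybenzoic acid, DMSO/fluorobenzene, 70 °C
Reagents that add atoms: none
Why: Dehydrogenation of each ketone through its enol. C11 and C1 are quaternary, so only the C13=C14 and C8=C9 alkenes can form.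

Step 6
Reactants: 12 bis-enone
Product: 13 2α-vinyl bis-enone
Conditions: LiN(SiMe3)2, THF, −78 °C; vinyl bromide, Pd2(dba)3 (cat.), P(tBu)3, 0 °C to rt
Reagents that add atoms: vinyl bromide, C=CBr
Why: Palladium-catalysed α-alkenylation of a ketone enolate at C2, the only enolisable position. The new bond forms on the α face, anti to the adjacent axial C15. The remaining C2–H is then equatorial and poorly aligned for re-enolisation.

Step 7
Reactants: 13 2α-vinyl bis-enone
Product: 14 8-iodo enone
Conditions: I2, pyridine, CH2Cl2, rt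
Reagents that add atoms: iodine, II
Why: α-Iodination of an enone by addition of pyridine to the β-carbon, iodination of the enolate and loss of pyridine. C9 is accessible, whereas C14 of the ring A enone is neopentylic and does not accept the amine.

Step 8
Reactants: 14 8-iodo enone
Product: 15 tert-butyl ester (C8–CH2–CO2tBu)
Conditions: BrZnCH2CO2tBu, Pd(dba)2 (cat.), P(tBu)3, THF, rt
Reagents that add atoms: (2-tert-butoxy-2-oxoethyl)zinc bromide, Br[Zn]CC(=O)OC(C)(C)C
Why: Negishi-type coupling of a Reformatsky reagent with the alkenyl iodide brings in C17 and C19 at the acid oxidation level, without a new stereocentre.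

Step 9
Reactants: 15 tert-butyl ester
Product: 16 8α,9α-epoxy ketone
Conditions: 30% H2O2, NaOH, MeOH, 0 °C
Reagents that add atoms: hydrogen peroxide, OO
Why: Weitz–Scheffer epoxidation: hydroperoxide adds to C9 from the α face because the β trajectory is 1,3-diaxial to C15, and ring closure gives the α-epoxide. The ring A enone is protected by its neopentylic β-carbon.

Step 10
Reactants: 16 8α,9α-epoxy ketone
Product: 17 9β-O,19-lactone with 8α-OH and C7 ketone
Conditions: CF3CO2H, CH2Cl2, 0 °C
Reagents that add atoms: none
Why: Acid cleaves the tert-butyl ester, and the carboxyl group opens the protonated epoxide at C9 with inversion. C8 is deactivated by the adjacent ketone, and opening at C9 is the trans-diaxial mode (Fürst–Plattner rule). This sets the 9β-oxygen and the 8α tertiary hydroxyl together.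

Step 11
Reactants: 17 9β-O,19-lactone ketone
Product: 19 7β-O,19-lactone with 7α-(trimethylsilylethynyl), 8α-OH and 9β-OSiEt3, via dilithium alkoxide 18 (not isolated)
Conditions: LiC≡CSiMe3 (3 equiv), THF, −78 to −20 °C; then Et3SiCl (1.1 equiv), −78 °C; aq. NH4Cl
Reagents that add atoms: lithium (trimethylsilyl)acetylide, [Li]C#C[Si](C)(C)C; chlorotriethylsilane, CC[Si](Cl)(CC)CC
Why: The acetylide adds to the α-alkoxy ketone, held by the lithium 8-alkoxide, along the equatorial trajectory because the axial one is blocked by syn-axial C15 and O9; this gives the axial 7β-alkoxide. That alkoxide attacks the neighbouring lactone carbonyl, the acyl group moves to O7, and the released secondary 9-alkoxide is silylated fastest. The hindered, conjugated C12 ketone should not compete.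

Step 12
Reactants: 19 7β-O,19-lactone
Product: 20 (17R)-17-methyl lactone
Conditions: LiN(iPr)2 (2.3 equiv), THF, −78 °C; MeI, −78 to −40 °C
Reagents that add atoms: iodomethane, CI
Why: Fráter–Seebach-type alkylation of the β-oxido lactone enolate on the convex face of the cis-fused bicycle, anti to the C8–C9 bond. This places C18 cis to the C8 oxygen (17R), and the alkoxide suppresses β-elimination.

Step 13
Reactants: 20 (17R)-17-methyl lactone
Product: 21 morpholine amide with free 7β-OH and 8α-OH
Conditions: morpholine, AlMe3, CH2Cl2, 0 to 35 °C; aq. potassium sodium tartrate work-up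
Reagents that add atoms: morpholine, C1COCCN1
Why: Weinreb-type aminolysis with the dimethylaluminium amide opens the hindered lactone. It frees the C7 hydroxyl for the key step and leaves C19 as a tertiary amide that a tertiary alkoxide does not acylate.

Step 14
Reactants: 21 morpholine amide
Product: 22 C3 aldehyde (expected to rest as its bridged lactol with the 8α-OH)
Conditions: O3, pyridine, CH2Cl2/MeOH, −78 °C (Sudan red end point); Me2S
Reagents that add atoms: ozone, [O-][O+]=O
Why: Ozonolysis cleaves the monosubstituted alkene far faster than the electron-poor enone or the silylalkyne. The syn-axial C8 hydroxyl should mask the aldehyde as a lactol, which protects it from retro-aldol cleavage.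

Step 15
Reactants: 22 C3 aldehyde
Product: 23 (E)-alkenyl pinacol boronate
Conditions: CrCl2, Cl2CHB(pin), LiI, THF, rt
Reagents that add atoms: 2-(dichloromethyl)-4,4,5,5-tetramethyl-1,3,2-dioxaborolane, ClC(Cl)B1OC(C)(C)C(C)(C)O1
Why: Takai–Utimoto olefination: the geminal dichromium reagent adds to the open-chain aldehyde and eliminates from the less crowded adduct to give the E alkene under neutral conditions.

Step 16
Reactants: 23 (E)-alkenyl pinacol boronate
Product: 24 (E)-4-methoxybenzyl enol ether
Conditions: Cu(OAc)2, 4-methoxybenzyl alcohol, Et3N, 4 Å MS, CH2Cl2, air, rt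
Reagents that add atoms: 4-methoxybenzyl alcohol, COc1ccc(CO)cc1
Why: Chan–Lam-type oxidative C–O coupling of an alkenyl boronate with an alcohol; transmetalation and reductive elimination keep the E geometry. The tertiary hydroxyls are too hindered to couple.

Step 17
Reactants: 24 (E)-4-methoxybenzyl enol ether
Product: 25 terminal alkyne
Conditions: K2CO3, MeOH, 0 °C
Reagents that add atoms: none
Why: Methanolysis of the alkynyl C–Si bond. The silyl ethers on oxygen, the amide and the enol ether are stable to brief mild base.

Step 18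
Reactants: 25 terminal alkyne
Product: 27 7α-allenyl carbinol, via Mannich base 26 (not isolated)
Conditions: (CH2O)n, CuI, dicyclohexylamine, dioxane, 100 °C
Reagents that add atoms: paraformaldehyde (as formaldehyde), C=O
Why: Crabbé homologation: a Mannich reaction gives the propargylic amine, and copper-mediated 1,5-hydride transfer then releases the terminal allene and the imine. The free tertiary hydroxyl is not a leaving group under these conditions.

Step 19
Reactants: 27 7α-allenyl carbinol
Product: 30 (2E,4S,6S)-6-chloro-7-ketone with the ten-membered ring, via dialkoxide 28 (not isolated), via dienolate 29 (not isolated)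
Conditions: KH, 18-crown-6, THF, 0 to 25 °C; then C2Cl6, −78 °C; AcOH, −78 °C
Reagents that add atoms: hexachloroethane, ClC(Cl)(Cl)C(Cl)(Cl)Cl
Why: Proposed new method: dialkoxide 28 should undergo an anionic oxy-Cope rearrangement in which the inner C5=C6 bond of the allene and the C3=C4 enol ether are the two π components, C2–C7 breaks and C4–C5 forms; the closest known reaction type is the anionic oxy-Cope ring expansion of 1,2-dialkenylcyclohexanols to cyclodec-5-enones with in-flask trapping of the enolate, and the thermal Cope rearrangement of 1,2,6-heptatrienes shows that an allene can be the 2π partner and keep its outer C=C as an exocyclic methylene. No ring is closed by cyclisation: the ten-membered ring arises by four-atom expansion of ring B through a chair-like six-membered transition state cis-fused to ring B (C1 equatorial, C8 axial), and loss of the allene together with enolate formation makes the step irreversible. The E geometry of C2=C3 follows from the rotamer that turns C4 towards the C2–H and away from quaternary C1. C4 is set by suprafacial bonding on the face from which C7 departs, so the E enol ether on the 2α-configured C2 should give 4S, and C5 becomes the exocyclic methylene carbon. The cross-conjugated dienolate 29 is chlorinated at its α-carbon C6, the kinetic site, on the outer face opposite to the transannular C2=C3 bond, which should give 6S. Hexachloroethane is chosen because it transfers chlorine to carbanions but not to the 8-alkoxide. The step needs the [3,3] shift to win over 5-endo attack of the alkoxide on the allene, α- over γ-chlorination and one enolate face; the tertiary amide, the silyl ethers and the non-enolisable ring A enone are spectators. The crown ether keeps the temperature low enough for the dienolate to hold the conformation in which it is born.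

Step 20
Reactants: 30 6-chloro-7-ketone
Product: 32 γ-lactone with 4-OPMB, 9-OSiEt3 and 11-OTBS, via hydroxy amide 31 (not isolated)
Conditions: Zn(BH4)2, Et2O, −40 °C; then AcOH, toluene, 40 °C
Reagents that add atoms: none
Why: Zinc bridges the C7 carbonyl and the free C8 hydroxyl (Cram chelate model), and hydride arrives from the face of C17, away from the C9 branch, to give the 7R alcohol (anti to O8). The activated α-chloro-α′-hydroxy ketone reacts well before the hindered enone. Mild acid then drives N-to-O acyl transfer onto O7, the only free secondary oxygen, with loss of morpholine.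

Step 21
Reactants: 32 γ-lactone bis-silyl ether
Product: 33 8,9,11-triol 4-PMB ether
Conditions: HF·pyridine, pyridine, THF, 0 °C to rt
Reagents that add atoms: none
Why: Fluoride-mediated cleavage of both silyl ethers. The buffered reagent should leave the allylic chloride, the lactone and the benzyl-type ether intact.

Step 22
Reactants: 33 8,9,11-triol 4-PMB ether
Product: 34 9,11-diacetate 4-PMB ether
Conditions: Ac2O, DMAP, Et3N, CH2Cl2, rt
Reagents that add atoms: acetic anhydride, CC(=O)OC(C)=O
Why: DMAP-catalysed acylation of the secondary C9 hydroxyl and of the tertiary α-ketol hydroxyl at C11. The C8 hydroxyl, flanked by three branched carbons and hydrogen-bonded to the lactone, should stay free.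

Step 23
Reactants: 34 9,11-diacetate 4-PMB ether
Product: 35 CNP0196166.1
Conditions: DDQ, CH2Cl2/pH 7 buffer, 0 °C
Reagents that add atoms: none
Why: Oxidative cleavage of the 4-methoxybenzyl ether by benzylic hydride abstraction and hydrolysis of the oxocarbenium ion. Buffered, cold conditions spare the bis-allylic alcohol and the acetates.

## Compound list

1 | 7-methyl-1,4-dioxaspiro[4.5]decan-8-one (racemic) | CC1CC2(CCC1=O)OCCO2 | starting material
2 | (R)-1-phenylethylamine | C[C@@H](N)c1ccccc1 | starting material
3 | pent-1-en-3-one | CCC(=O)C=C | starting material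
4 | imine of 1 with 2 (C1 epimers interconvert through the enamine) | CC1CC2(CCC1=N[C@H](C)c1ccccc1)OCCO2 | intermediate
5 | C1-alkylated imine with quaternary C1 | CCC(=O)CC[C@]1(C)CC2(CCC1=N[C@H](C)c1ccccc1)OCCO2 | intermediate
6 | (R)-7-methyl-7-(3-oxopentyl)-1,4-dioxaspiro[4.5]decan-8-one | CCC(=O)CC[C@]1(C)CC2(CCC1=O)OCCO2 | intermediate
7 | bicyclic enone ketal (C10=C11–C12=O, C7 dioxolane, 1R) | C[C@]12CCC(=O)C(C)=C1CCC1(OCCO1)C2 | intermediate
8 | lithium C11=C12 enolate, H-10 α | [Li+].C[C@]12CCC([O-])=C(C)[C@@H]1CCC1(OCCO1)C2 | intermediate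
9 | tert-butyldimethylsilyl enol ether of 8 | C[C@]12CCC(O[Si](C)(C)C(C)(C)C)=C(C)[C@@H]1CCC1(OCCO1)C2 | intermediate
10 | 11α-silyloxy 12-ketone, C7 dioxolane | C[C@]12CCC(=O)[C@@](C)(O[Si](C)(C)C(C)(C)C)[C@@H]1CCC1(OCCO1)C2 | intermediate
11 | 7,12-diketone, 11α-OTBS, 11β-methyl | C[C@]12CCC(=O)[C@@](C)(O[Si](C)(C)C(C)(C)C)[C@@H]1CCC(=O)C2 | intermediate
12 | bis-enone (C13=C14 and C8=C9) | C[C@]12C=CC(=O)[C@@](C)(O[Si](C)(C)C(C)(C)C)[C@@H]1C=CC(=O)C2 | intermediate
13 | 2α-vinyl bis-enone | C[C@]12C=CC(=O)[C@@](C)(O[Si](C)(C)C(C)(C)C)[C@@H]1C=CC(=O)[C@H]2C=C | intermediate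
14 | 8-iodo-2α-vinyl bis-enone | C[C@]12C=CC(=O)[C@@](C)(O[Si](C)(C)C(C)(C)C)[C@@H]1C=C(I)C(=O)[C@H]2C=C | intermediate
15 | 8-(tert-butoxycarbonylmethyl) enone | C[C@]12C=CC(=O)[C@@](C)(O[Si](C)(C)C(C)(C)C)[C@@H]1C=C(CC(=O)OC(C)(C)C)C(=O)[C@H]2C=C | intermediate
16 | 8α,9α-epoxy ketone | C[C@]12C=CC(=O)[C@@](C)(O[Si](C)(C)C(C)(C)C)[C@@H]1[C@H]3O[C@@]3(CC(=O)OC(C)(C)C)C(=O)[C@H]2C=C | intermediate
17 | 9β-O,19-lactone, 8α-OH, C7 ketone | C[C@]12C=CC(=O)[C@@](C)(O[Si](C)(C)C(C)(C)C)[C@@H]1[C@@H]3OC(=O)C[C@]3(O)C(=O)[C@H]2C=C | intermediate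
18 | dilithium 8,9-dialkoxide of the 7β-O,19-lactone | [Li+].[Li+].C[C@]12C=CC(=O)[C@@](C)(O[Si](C)(C)C(C)(C)C)[C@@H]1[C@H]([O-])[C@]([O-])(CC(=O)O3)[C@@]3(C#C[Si](C)(C)C)[C@H]2C=C | intermediate
19 | 7β-O,19-lactone, 7α-(trimethylsilylethynyl), 8α-OH, 9β-OSiEt3 | C[C@]12C=CC(=O)[C@@](C)(O[Si](C)(C)C(C)(C)C)[C@@H]1[C@H](O[Si](CC)(CC)CC)[C@](O)(CC(=O)O3)[C@@]3(C#C[Si](C)(C)C)[C@H]2C=C | intermediate
20 | (17R)-17-methyl lactone | C[C@]12C=CC(=O)[C@@](C)(O[Si](C)(C)C(C)(C)C)[C@@H]1[C@H](O[Si](CC)(CC)CC)[C@](O)([C@@H](C)C(=O)O3)[C@@]3(C#C[Si](C)(C)C)[C@H]2C=C | intermediate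
21 | morpholine amide, 7β-OH, 8α-OH, 2α-vinyl | C[C@]12C=CC(=O)[C@@](C)(O[Si](C)(C)C(C)(C)C)[C@@H]1[C@H](O[Si](CC)(CC)CC)[C@](O)([C@@H](C)C(=O)N3CCOCC3)[C@@](O)(C#C[Si](C)(C)C)[C@H]2C=C | intermediate
22 | C3 aldehyde (open form of the bridged lactol) | C[C@]12C=CC(=O)[C@@](C)(O[Si](C)(C)C(C)(C)C)[C@@H]1[C@H](O[Si](CC)(CC)CC)[C@](O)([C@@H](C)C(=O)N3CCOCC3)[C@@](O)(C#C[Si](C)(C)C)[C@H]2C=O | intermediate
23 | (E)-alkenyl pinacol boronate | C[C@]12C=CC(=O)[C@@](C)(O[Si](C)(C)C(C)(C)C)[C@@H]1[C@H](O[Si](CC)(CC)CC)[C@](O)([C@@H](C)C(=O)N3CCOCC3)[C@@](O)(C#C[Si](C)(C)C)[C@H]2/C=C/B3OC(C)(C)C(C)(C)O3 | intermediate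
24 | (E)-4-methoxybenzyl enol ether, silylalkyne | C[C@]12C=CC(=O)[C@@](C)(O[Si](C)(C)C(C)(C)C)[C@@H]1[C@H](O[Si](CC)(CC)CC)[C@](O)([C@@H](C)C(=O)N3CCOCC3)[C@@](O)(C#C[Si](C)(C)C)[C@H]2/C=C/OCc3ccc(OC)cc3 | intermediate
25 | terminal alkyne | C[C@]12C=CC(=O)[C@@](C)(O[Si](C)(C)C(C)(C)C)[C@@H]1[C@H](O[Si](CC)(CC)CC)[C@](O)([C@@H](C)C(=O)N3CCOCC3)[C@@](O)(C#C)[C@H]2/C=C/OCc3ccc(OC)cc3 | intermediate
26 | propargylic dicyclohexylamine (Mannich base) | C[C@]12C=CC(=O)[C@@](C)(O[Si](C)(C)C(C)(C)C)[C@@H]1[C@H](O[Si](CC)(CC)CC)[C@](O)([C@@H](C)C(=O)N3CCOCC3)[C@@](O)(C#CCN(C3CCCCC3)C3CCCCC3)[C@H]2/C=C/OCc3ccc(OC)cc3 | intermediate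
27 | 7α-allenyl carbinol (oxy-Cope substrate) | C[C@]12C=CC(=O)[C@@](C)(O[Si](C)(C)C(C)(C)C)[C@@H]1[C@H](O[Si](CC)(CC)CC)[C@](O)([C@@H](C)C(=O)N3CCOCC3)[C@@](O)(C=C=C)[C@H]2/C=C/OCc3ccc(OC)cc3 | intermediate
28 | dipotassium 7,8-dialkoxide of 27 | [K+].[K+].C[C@]12C=CC(=O)[C@@](C)(O[Si](C)(C)C(C)(C)C)[C@@H]1[C@H](O[Si](CC)(CC)CC)[C@]([O-])([C@@H](C)C(=O)N3CCOCC3)[C@@]([O-])(C=C=C)[C@H]2/C=C/OCc3ccc(OC)cc3 | intermediate
29 | dipotassium dienolate 8-alkoxide of the ten-membered ring | [K+].[K+].[O-]/C2=C/C(=C)[C@@H](OCc3ccc(OC)cc3)/C=C/[C@@]1(C)C=CC(=O)[C@@](C)(O[Si](C)(C)C(C)(C)C)[C@@H]1[C@H](O[Si](CC)(CC)CC)[C@]2([O-])[C@@H](C)C(=O)N3CCOCC3 | intermediate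
30 | (2E,4S,6S)-6-chloro-7-ketone, ten-membered ring | C=C1[C@@H](OCc3ccc(OC)cc3)/C=C/[C@@]2(C)C=CC(=O)[C@@](C)(O[Si](C)(C)C(C)(C)C)[C@@H]2[C@H](O[Si](CC)(CC)CC)[C@](O)([C@@H](C)C(=O)N3CCOCC3)C(=O)[C@H]1Cl | intermediate
31 | (7R)-hydroxy amide | C=C1[C@@H](OCc3ccc(OC)cc3)/C=C/[C@@]2(C)C=CC(=O)[C@@](C)(O[Si](C)(C)C(C)(C)C)[C@@H]2[C@H](O[Si](CC)(CC)CC)[C@](O)([C@@H](C)C(=O)N3CCOCC3)[C@@H](O)[C@H]1Cl | intermediate
32 | γ-lactone, 4-OPMB, 9-OSiEt3, 11-OTBS | C=C1[C@@H](OCc3ccc(OC)cc3)/C=C/[C@@]2(C)C=CC(=O)[C@@](C)(O[Si](C)(C)C(C)(C)C)[C@@H]2[C@H](O[Si](CC)(CC)CC)[C@]2(O)[C@@H](C)C(=O)O[C@H]2[C@H]1Cl | intermediate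
33 | 8,9,11-triol 4-PMB ether | C=C1[C@@H](OCc3ccc(OC)cc3)/C=C/[C@@]2(C)C=CC(=O)[C@@](C)(O)[C@@H]2[C@H](O)[C@]2(O)[C@@H](C)C(=O)O[C@H]2[C@H]1Cl | intermediate
34 | 9,11-diacetate 4-PMB ether | C=C1[C@@H](OCc3ccc(OC)cc3)/C=C/[C@@]2(C)C=CC(=O)[C@@](C)(OC(C)=O)[C@@H]2[C@H](OC(C)=O)[C@]2(O)[C@@H](C)C(=O)O[C@H]2[C@H]1Cl | intermediate
35 | CNP0196166.1 | C=C1[C@@H](O)/C=C/[C@@]2(C)C=CC(=O)[C@@](C)(OC(C)=O)[C@@H]2[C@H](OC(C)=O)[C@]2(O)[C@@H](C)C(=O)O[C@H]2[C@H]1Cl | target

## Step count and least certain steps

Total step count: 23. Longest linear sequence: 23 steps (the route is linear from 1).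

Step 19 (key step, proposed new method). The most likely failures are: 5-endo attack of the C7 alkoxide on the allene instead of the [3,3] shift; transfer of the C9 silyl group to the syn-axial C7 alkoxide, which would stall the rearrangement; and chlorination at C16 or on the wrong enolate face once the ring relaxes. The fallback uses known chemistry and sets out from 25. The lithium acetylide is methylated (n-BuLi, MeI, THF/DMPU) to give the 1-propynyl carbinol F1. The alkyne version of the anionic oxy-Cope ring expansion (KH, 18-crown-6), a documented reaction type, then gives the ten-membered allenolate, which on protonation becomes the conjugated enone F2. Kinetic deprotonation of its C16 methyl with KN(SiMe3)2 regenerates the cross-conjugated dienolate, and hexachloroethane then returns the route to 30.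

Step 6. The β,γ-unsaturated ketone may drift into conjugation or be alkenylated twice under the basic conditions, because the new C2–H is doubly activated. The fallback sets out from 12: Michael addition of its lithium enolate to phenyl vinyl sulfoxide gives the sulfoxide F3, and thermal syn-elimination in toluene returns to 13 without base.

Step 11. Acyl migration from O9 to O7 may be incomplete, or a tertiary alkoxide may be silylated, so the one-flask kinetic trapping may give a mixture; addition on the wrong carbonyl face is the second risk. The fallback sets out from 17: the acetylide adduct is quenched with water and isolated as the hydroxy lactone F4. In a separate operation F4 is silylated with Et3SiCl under equilibrating base (imidazole, DMAP), where only the migrated lactone offers a secondary hydroxyl (Curtin–Hammett control); this returns to 19.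

Step 15. The aldehyde may stay locked as the bridged lactol and resist the chromium reagent, and basic alternatives would invite retro-aldol opening of ring B. The fallback sets out from 21 and avoids the aldehyde: cross-metathesis of the vinyl group with vinylboronic acid pinacol ester (second-generation Hoveyda–Grubbs catalyst) gives 23 directly. This fallback makes no new compound (F0).

Step 20. Hydride delivery may follow peripheral attack on the macrocycle instead of the chelate, which would give the C7 epimer. The fallback sets out from 30: the epimeric alcohol, the (7S)-hydroxy amide F5, is converted into the mesylate F6. On warming, the amide oxygen displaces the mesylate with inversion at C7, and hydrolysis of the iminium lactone returns to 32.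

## Further compounds

F1 | step 19 | 1-propynyl carbinol | C[C@]12C=CC(=O)[C@@](C)(O[Si](C)(C)C(C)(C)C)[C@@H]1[C@H](O[Si](CC)(CC)CC)[C@](O)([C@@H](C)C(=O)N3CCOCC3)[C@@](O)(C#CC)[C@H]2/C=C/OCc3ccc(OC)cc3
F2 | step 19 | (5Z)-5-methyl-5-en-7-one of the ten-membered ring (conjugated enone) | O=C1/C=C(C)\[C@@H](OCc3ccc(OC)cc3)/C=C/[C@@]2(C)C=CC(=O)[C@@](C)(O[Si](C)(C)C(C)(C)C)[C@@H]2[C@H](O[Si](CC)(CC)CC)[C@]1(O)[C@@H](C)C(=O)N3CCOCC3
F3 | step 6 | 2α-[2-(phenylsulfinyl)ethyl] bis-enone (both sulfur epimers) | C[C@]12C=CC(=O)[C@@](C)(O[Si](C)(C)C(C)(C)C)[C@@H]1C=CC(=O)[C@H]2CCS(=O)c1ccccc1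
F4 | step 11 | hydroxy 9β-O,19-lactone with 7β-OH and 8α-OH | C[C@]12C=CC(=O)[C@@](C)(O[Si](C)(C)C(C)(C)C)[C@@H]1[C@@H]3OC(=O)C[C@]3(O)[C@@](O)(C#C[Si](C)(C)C)[C@H]2C=C
F0 | step 15 | none | none
F5 | step 20 | (7S)-hydroxy amide | C=C1[C@@H](OCc3ccc(OC)cc3)/C=C/[C@@]2(C)C=CC(=O)[C@@](C)(O[Si](C)(C)C(C)(C)C)[C@@H]2[C@H](O[Si](CC)(CC)CC)[C@](O)([C@@H](C)C(=O)N3CCOCC3)[C@H](O)[C@H]1Cl
F6 | step 20 | 7-mesylate of the (7S)-hydroxy amide | C=C1[C@@H](OCc3ccc(OC)cc3)/C=C/[C@@]2(C)C=CC(=O)[C@@](C)(O[Si](C)(C)C(C)(C)C)[C@@H]2[C@H](O[Si](CC)(CC)CC)[C@](O)([C@@H](C)C(=O)N3CCOCC3)[C@H](OS(C)(=O)=O)[C@H]1Cl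
A1 | alternative 1 | seco-diene for ring-closing metathesis at C2=C3 | C=C[C@H](OCc1ccc(OC)cc1)C(=C)[C@H](Cl)[C@@H]1OC(=O)[C@H](C)[C@@]1(O)[C@@H](OC(C)=O)[C@H]1[C@](C)(OC(C)=O)C(=O)C=C[C@]1(C)C=C
A2 | alternative 2 | tricyclic 7-hydroxy 3-mesylate for Wharton–Grob fragmentation | C[C@]12C=CC(=O)[C@@](C)(O[Si](C)(C)C(C)(C)C)[C@@H]1[C@H](O[Si](CC)(CC)CC)[C@](O)([C@@H](C)C(=O)N1CCOCC1)[C@@]3(O)CC(=C)[C@@H](OCc1ccc(OC)cc1)[C@@H](OS(C)(=O)=O)[C@H]23
A3 | alternative 3 | 2-hydroxy-2-vinyl-7-allenyl decalin for the reversed oxy-Cope | C[C@]12C=CC(=O)[C@@](C)(O[Si](C)(C)C(C)(C)C)[C@@H]1[C@H](O[Si](CC)(CC)CC)[C@](O)([C@@H](C)C(=O)N3CCOCC3)[C@@H](C=C=C)[C@]2(O)C=C
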